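The constants come from no measurement; the flask was simulated.

Reagent charged at twice the substrate tempts you to expect full conversion, but the reagent also consumes itself.

    reagent in the reaction phase ⇌ reagent in the second phase, rate k1*([reagent in the reaction phase] - [reagent in the second phase]/K1) per volume of the first phase (K1 = 0.425, k1 = 0.800 /min)
    2 reagent in the reaction phase → self-condensation product (k2 = 0.979 /M/min)
    crystals ⇌ target, rate k3*(cs3 - [target]) while solid is left; crystals form when [target] > cs3 (cs3 = 1.8 mM, k3 = 0.125 /min)
    substrate + reagent in the reaction phase → target (k4 = 0.151 /M/min)

substrate 0.051 M; reagent in the second phase 0.102 M; time 8.0 h; volume of the second phase over the first 1.0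

- amounts and yields of target count crystals too
- where a step has two of a species, its rate is k times that concentration squared, and two are used at each turn
- in the second phase: reagent in the second phase; everything else is in the first
- charges count per volume of the first phase; a concentration in a rate is the amount of a species over the volume of its own phase; every rate counts per litre of the first phase
- given per volume of solution although it is solid: crystals
- run time (flask): 8.0 h

1. how much target and crystals together there is at 8.0 h, in percent of the substrate charged
2. concentration of target in solution at 2.0 h, in percent of saturation
3. the change that raises the amount of target and crystals together at 8.0 h, in percent of the substrate charged most ("none" if none brings more than 2 percentage points) (Saturday's / Friday's / Monday's / Wednesday's / none)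
4. amount of target and crystals together at 8.0 h, in percent of the substrate charged, after Monday's

- Saturday's: doubling the transfer coefficient of step 1, all else as stated
- Friday's: doubling the dissolution coefficient of step 3, all else as stated
- Monday's: doubling the solubility in step 3, all else as stated
- Wednesday's: doubling the amount of reagent in the second phase, all else as stated

Let R be the reagent in the reaction phase and S the substrate. The phases balance within 0.373 min. The reaction phase then holds a fraction f = 0.702 of the reagent, and R starts at Rs = 0.0716 M. That balance comes faster than the opening self-condensation lifetime of 10.2 min, so I expect little from Saturday's.

Carry the crossover concentration R* = k4 S / (2 k2), the level of R at which self-condensation and target formation use reagent equally. With S as charged, it is 3.93 mM, so Rs stands 18.2 times above it. Holding S there, dR/dt = −(R/τ)(1 + R/R*), with τ = 3.08 h.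

Target plus crystals starts at 0.0108 /min as a fraction of the substrate, and target reaches solubility after 3.27 min. The knee, R = R*, comes at 1.97 h, about the earlier time asked. Crystals take up target with a lifetime of 8.00 min, shorter than 2.0 h, so with R at R* and S as charged, my solution there stands at 113% of saturation.

Past the knee, R decays with lifetime τ. The exposure ∫R dt is ln(1 + (Rs/R*)g) / (2 k2 f), where g = 0.925, and the converted fraction is 1 − exp(−k4∫R dt). My reckoning gives 27.1% at 8.0 h, on the way to a level of 27.7%. Wednesday's gives 32.3%, a gain of 5.2 percentage points, more than the threshold.

The forecast gives, in the order asked, 28.6%, 112%, Wednesday's and 28.6%, its yield above mine, and holds that “Target never reacts further, so step 3 changes nothing in target plus crystals.”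

The flask gives 28.6%, 112%, Wednesday's and 28.6%, with Wednesday's gaining 5.6 points. At 8.00 h, this flask has R = 4.82 × 10⁻⁴ M and 71.4% of its substrate left. That puts R* at 2.81 mM, and R/R* at 0.172. In the neighbour with 0.20 M of substrate, S as charged gives R* = 15.4 mM, and Rs stands 4.65 times above it. The same exposure formula gives 17.3% for that neighbour, which holds 18.5%.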